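**Retrosynthetic overview**
1. Target ⇐ heptabenzyl ether, by global hydrogenolysis.
2. Interflavan C4–C8 bond ⇐ Friedel–Crafts opening of a 2,3-cis flav-3-ene oxide by tetra-O-benzylcatechin; this sets 4β and leaves the 3-OH free.
3. Flavene oxide ⇐ one operation that closes ring C of the upper unit (C3–C4 bond) and the oxirane: a sulfonium-ylide epoxy-annulation onto an ortho aldehyde.
4. Annulation precursor ⇐ SNAr aryl ether formation (C8a–O1, retention at C2) between an (R)-β-hydroxy sulfide (from CBS reduction) and a fluoro-dibenzyloxybenzaldehyde.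
5. Ring order: rings A and B and the whole lower unit are bought; upper ring C and the oxirane form together in step 5; the oxirane is reopened in step 7.

Assumption: the target as drawn is epiafzelechin-(4β→8)-catechin (upper unit 2R,3R,4R, 2,3-cis-3,4-trans; lower unit (+)-catechin, 2R,3S); α/β follow the usual flavan drawing (the 2-aryl group of a 2R unit is α); thiophenol, benzyl alcohol, benzyl bromide and 2-(trimethylsilyl)phenyl triflate are bought.

Step 1
Reactants: 1 2-bromo-1-[4-(benzyloxy)phenyl]ethan-1-one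
Product: 2 1-[4-(benzyloxy)phenyl]-2-(phenylsulfanyl)ethan-1-one
Conditions: PhSH (1.05 equiv), K2CO3 (1.1 equiv), acetone, 0 °C to rt
Reagents that add atoms: thiophenol, Sc1ccccc1
Why: SN2 thioetherification of an α-bromo ketone; no stereocenter is formed.

Step 2
Reactants: 2 1-[4-(benzyloxy)phenyl]-2-(phenylsulfanyl)ethan-1-one
Product: 3 (1R)-1-[4-(benzyloxy)phenyl]-2-(phenylsulfanyl)ethan-1-ol
Conditions: (R)-Me-CBS [(R)-1-methyl-3,3-diphenyltetrahydro-1H,3H-pyrrolo[1,2-c][1,3,2]oxazaborole] (10 mol%), BH3·SMe2 (1.0 equiv), THF, −20 °C; MeOH quench; recrystallise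
Reagents that add atoms: none
Why: Corey–Bakshi–Shibata reduction; with the aryl group as the large substituent the (R)-catalyst delivers hydride to the face that gives the (R)-carbinol (the future C2), as with α-halo acetophenones.

Step 3
Reactants: 4 2,4,6-trifluorobenzaldehyde
Product: 5 2,4-bis(benzyloxy)-6-fluorobenzaldehyde
Conditions: BnOH (2.0 equiv), NaH (2.0 equiv), DMF, −20 °C to 0 °C
Reagents that add atoms: benzyl alcohol, OCc1ccccc1
Why: two successive SNAr reactions activated by the formyl group (para fluorine, then one ortho fluorine); each alkoxy group lowers the reactivity, so the third fluorine survives at 2.0 equiv.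

Step 4
Reactants: 3 (1R)-1-[4-(benzyloxy)phenyl]-2-(phenylsulfanyl)ethan-1-ol; 5 2,4-bis(benzyloxy)-6-fluorobenzaldehyde
Product: 6 2,4-bis(benzyloxy)-6-{(1R)-1-[4-(benzyloxy)phenyl]-2-(phenylsulfanyl)ethoxy}benzaldehyde
Conditions: NaH (1.1 equiv), DMF, 0 °C to 40 °C
Reagents that add atoms: none
Why: SNAr of the sodium alkoxide of 3 at the fluorine ortho to the aldehyde; the carbinol C–O bond is not broken, so C2 keeps its R configuration.

Step 5
Reactants: 6 2,4-bis(benzyloxy)-6-{(1R)-1-[4-(benzyloxy)phenyl]-2-(phenylsulfanyl)ethoxy}benzaldehyde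
Product: 10 (1aR,2R,7bR)-5,7-bis(benzyloxy)-2-[4-(benzyloxy)phenyl]-1a,7b-dihydro-2H-oxireno[2,3-c]chromene, via S-aryl sulfonium zwitterion 7 (not isolated), via diphenylsulfonium ylide 8 (not isolated), via sulfonium alkoxide betaine 9 (not isolated)
Conditions: 2-(trimethylsilyl)phenyl triflate (1.5 equiv), CsF (3.0 equiv), MeCN (0.02 M), 0 °C to rt; filter through basic Al2O3, use crude
Reagents that add atoms: none
Why: Proposed new method: the thioether sulfur adds to benzyne (from the silyl triflate and CsF) to give zwitterion 7, whose aryl anion removes the only available α-proton (1,4-shift) to give ylide 8; 6-exo addition of the ylide carbon to the ortho aldehyde forms the C3–C4 bond through a half-chair in which the bulky Ph2S+ group lies anti to the C2 aryl group and anti to the new alkoxide (betaine 9), and the alkoxide then displaces Ph2S with inversion at C3, so ring C and the oxirane close in one operation with the oxirane cis-fused on the face of the 2-aryl group (1aR and 7bR, C2 unchanged); closest known reaction types are the intramolecular Corey–Chaykovsky epoxidation in epoxy-annulations of vinylsulfonium salts with hydroxy or amino carbonyl compounds, and aryne-triggered sulfonium ylide formation from thioethers.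

Step 6
Reactants: 11 (+)-catechin
Product: 12 5,7,3',4'-tetra-O-benzyl-(+)-catechin
Conditions: BnBr (4.4 equiv), K2CO3 (4.4 equiv), DMF, 0 °C to rt
Reagents that add atoms: benzyl bromide, BrCc1ccccc1
Why: Williamson etherification of the four phenols (the secondary 3-OH is not alkylated by carbonate base); the stereocenters are untouched.

Step 7
Reactants: 10 (1aR,2R,7bR)-5,7-bis(benzyloxy)-2-[4-(benzyloxy)phenyl]-1a,7b-dihydro-2H-oxireno[2,3-c]chromene; 12 5,7,3',4'-tetra-O-benzyl-(+)-catechin
Product: 13 5,7,4'-tri-O-benzyl-epiafzelechin-(4β→8)-5,7,3',4'-tetra-O-benzylcatechin (upper unit 2R,3R,4R, lower unit 2R,3S)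
Conditions: BF3·OEt2 (10 mol%), CH2Cl2, −78 °C to −40 °C; the catechin nucleophile in threefold excess, the epoxide added slowly, unreacted nucleophile recovered on silica
Reagents that add atoms: none
Why: Friedel–Crafts opening of the benzylic epoxide (C4 cation stabilised by the 5,7-dialkoxy ring A); C8 of 12 attacks C4 anti to the oxirane oxygen and to the 2-aryl group, giving the 4β (4R) aryl group and the free 3α (3R) hydroxyl, with every atom of both partners kept in the product.

Step 8
Reactants: 13 5,7,4'-tri-O-benzyl-epiafzelechin-(4β→8)-5,7,3',4'-tetra-O-benzylcatechin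
Product: 14 gambiriin C [epiafzelechin-(4β→8)-catechin, upper unit 2R,3R,4R, lower unit 2R,3S]
Conditions: H2 (balloon), Pd(OH)2/C, THF/MeOH/H2O, rt
Reagents that add atoms: none
Why: hydrogenolysis of the seven benzyl ethers under neutral conditions; the ring C ethers, the interflavan bond and all five stereocenters are unaffected.

**Compound list**
1 | 2-bromo-1-[4-(benzyloxy)phenyl]ethan-1-one | O=C(CBr)c1ccc(OCc2ccccc2)cc1 | starting material
2 | 1-[4-(benzyloxy)phenyl]-2-(phenylsulfanyl)ethan-1-one | O=C(CSc1ccccc1)c1ccc(OCc2ccccc2)cc1 | intermediate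
3 | (1R)-1-[4-(benzyloxy)phenyl]-2-(phenylsulfanyl)ethan-1-ol | O[C@@H](CSc1ccccc1)c1ccc(OCc2ccccc2)cc1 | intermediate
4 | 2,4,6-trifluorobenzaldehyde | O=Cc1c(F)cc(F)cc1F | starting material
5 | 2,4-bis(benzyloxy)-6-fluorobenzaldehyde | O=Cc1c(F)cc(OCc2ccccc2)cc1OCc1ccccc1 | intermediate
6 | 2,4-bis(benzyloxy)-6-{(1R)-1-[4-(benzyloxy)phenyl]-2-(phenylsulfanyl)ethoxy}benzaldehyde | O=Cc1c(O[C@@H](CSc2ccccc2)c2ccc(OCc3ccccc3)cc2)cc(OCc2ccccc2)cc1OCc1ccccc1 | intermediate
7 | S-aryl sulfonium zwitterion (not isolated): 2-{[(2R)-2-[3,5-bis(benzyloxy)-2-formylphenoxy]-2-[4-(benzyloxy)phenyl]ethyl](phenyl)sulfonio}benzen-1-ide (configuration at sulfur undefined) | [C-]1=CC=CC=C1[S+](c1ccccc1)C[C@H](Oc1cc(OCc2ccccc2)cc(OCc2ccccc2)c1C=O)c1ccc(OCc2ccccc2)cc1 | intermediate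
8 | diphenylsulfonium ylide (not isolated): (2R)-2-[3,5-bis(benzyloxy)-2-formylphenoxy]-2-[4-(benzyloxy)phenyl]-1-(diphenylsulfonio)ethan-1-ide | [CH-]([S+](c1ccccc1)c1ccccc1)[C@H](Oc1cc(OCc2ccccc2)cc(OCc2ccccc2)c1C=O)c1ccc(OCc2ccccc2)cc1 | intermediate
9 | sulfonium alkoxide betaine (not isolated): (2R,3S,4R)-5,7-bis(benzyloxy)-2-[4-(benzyloxy)phenyl]-3-(diphenylsulfonio)chroman-4-olate (S+ trans to the 2-aryl group and trans to O−) | c1ccc(COc2ccc(cc2)[C@H]2Oc3cc(OCc4ccccc4)cc(OCc4ccccc4)c3[C@@H]([O-])[C@@H]2[S+](c2ccccc2)c2ccccc2)cc1 | intermediate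
10 | (1aR,2R,7bR)-5,7-bis(benzyloxy)-2-[4-(benzyloxy)phenyl]-1a,7b-dihydro-2H-oxireno[2,3-c]chromene (5,7,4'-tri-O-benzyl flav-3-ene 3α,4α-oxide; oxirane oxygen and 2-aryl group on the same face) | c1ccc(COc2ccc(cc2)[C@H]2Oc3cc(OCc4ccccc4)cc(OCc4ccccc4)c3[C@H]3O[C@@H]23)cc1 | intermediate
11 | (+)-catechin (2R,3S) | O[C@H]1Cc2c(O)cc(O)cc2O[C@@H]1c1ccc(O)c(O)c1 | starting material
12 | 5,7,3',4'-tetra-O-benzyl-(+)-catechin | O[C@H]1Cc2c(OCc3ccccc3)cc(OCc3ccccc3)cc2O[C@@H]1c1ccc(OCc2ccccc2)c(OCc2ccccc2)c1 | intermediate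
13 | 5,7,4'-tri-O-benzyl-epiafzelechin-(4β→8)-5,7,3',4'-tetra-O-benzylcatechin (upper 2R,3R,4R; lower 2R,3S) | C(Oc1ccc([C@H]2Oc3cc(OCc5ccccc5)cc(OCc5ccccc5)c3[C@H](c3c(OCc5ccccc5)cc(OCc5ccccc5)c4c3O[C@H](c3ccc(OCc5ccccc5)c(OCc5ccccc5)c3)[C@@H](O)C4)[C@H]2O)cc1)c1ccccc1 | intermediate
14 | gambiriin C, epiafzelechin-(4β→8)-catechin (upper 2R,3R,4R; lower 2R,3S) | Oc1ccc([C@H]2Oc3cc(O)cc(O)c3[C@H](c3c(O)cc(O)c4c3O[C@H](c3ccc(O)c(O)c3)[C@@H](O)C4)[C@H]2O)cc1 | target

**Totals.** 8 steps; longest linear sequence 6 (steps 1, 2, 4, 5, 7, 8).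

**Three steps most likely to fail, each with a fallback**

1. Step 5, the ylide epoxy-annulation. The ylide may expel the aryloxide (β-elimination) before it cyclises, which would erode the C2 configuration. Only the betaine with sulfonium and alkoxide trans can close to the oxirane, and the facial preference (sulfonium anti to the 2-aryl group) is predicted, not proven. The fallback sets out from 5 and returns at 10, building ring C first and the oxirane afterwards.
   - Hydroxide SNAr (KOH, DMSO/H2O, 80 °C) gives 2,4-bis(benzyloxy)-6-hydroxybenzaldehyde F1.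
   - An oxa-Michael/aldol condensation domino with (E)-3-[4-(benzyloxy)phenyl]prop-2-enal under iminium catalysis ((S)-2-[diphenyl(trimethylsilyloxy)methyl]pyrrolidine, 2-nitrobenzoic acid, toluene) gives (2R)-5,7-bis(benzyloxy)-2-[4-(benzyloxy)phenyl]-2H-chromene-3-carbaldehyde F2. The (S)-catalyst is chosen on the usual shielding model, in which the phenoxide adds to the enal β-carbon on the face away from the diphenyl(silyloxy)methyl group; this sense should be confirmed on the first batch.
   - Decarbonylation with RhCl(PPh3)3 (toluene, 110 °C) gives the flav-3-ene (2S)-5,7-bis(benzyloxy)-2-[4-(benzyloxy)phenyl]-2H-chromene F3 (same spatial arrangement at C2; only the CIP descriptor changes).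
   - N-Bromosuccinimide in THF/H2O adds bromine anti to the 2-aryl group and water trans at C4 to give (2R,3S,4R)-5,7-bis(benzyloxy)-2-[4-(benzyloxy)phenyl]-3-bromochroman-4-ol F4.
   - K2CO3 in MeOH then closes the oxirane on the face of the aryl group, returning to 10.

2. Step 4, the SNAr etherification. A hindered secondary alkoxide must attack an arene that already carries two alkoxy groups, and hydride transfer from the alkoxide to the aldehyde can compete. The fallback sets out from 3 and 4 and returns at 6, reversing the order of the substitutions. The lithium alkoxide of 3 (LiN(SiMe3)2, toluene/THF, −40 °C) attacks the far more electrophilic 4 at an ortho fluorine (lithium chelation to the formyl oxygen) to give 2-{(1R)-1-[4-(benzyloxy)phenyl]-2-(phenylsulfanyl)ethoxy}-4,6-difluorobenzaldehyde F5. The two remaining fluorines are then exchanged with BnOH/NaH in DMF to reach 6.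

3. Step 7, the epoxide arylation. Compound 10 is very acid-labile: a 1,2-hydride shift to the flavan-3-one or elimination can outrun arylation, and some C6 attack or further oligomerisation is possible. The fallback sets out from 10 and returns at 13. The epoxide is first trapped with 2-ethoxyethanol (pyridinium p-toluenesulfonate cat., CH2Cl2, −20 °C; anti opening at C4) as the bench-stable ether (2R,3R,4S)-5,7-bis(benzyloxy)-2-[4-(benzyloxy)phenyl]-4-(2-ethoxyethoxy)chroman-3-ol F6. Its C4–O bond is then ionised with Me3SiOTf (CH2Cl2, −78 °C) in the presence of a fourfold excess of 12; the same C4 cation is captured on the β face and the route rejoins at 13.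

**Further compounds**
F1 | step 5 | 2,4-bis(benzyloxy)-6-hydroxybenzaldehyde | O=Cc1c(O)cc(OCc2ccccc2)cc1OCc1ccccc1
F2 | step 5 | (2R)-5,7-bis(benzyloxy)-2-[4-(benzyloxy)phenyl]-2H-chromene-3-carbaldehyde | O=CC1=Cc2c(OCc3ccccc3)cc(OCc3ccccc3)cc2O[C@@H]1c1ccc(OCc2ccccc2)cc1
F3 | step 5 | (2S)-5,7-bis(benzyloxy)-2-[4-(benzyloxy)phenyl]-2H-chromene | C1=Cc2c(OCc3ccccc3)cc(OCc3ccccc3)cc2O[C@@H]1c1ccc(OCc2ccccc2)cc1
F4 | step 5 | (2R,3S,4R)-5,7-bis(benzyloxy)-2-[4-(benzyloxy)phenyl]-3-bromochroman-4-ol | c1ccc(COc2ccc(cc2)[C@H]2Oc3cc(OCc4ccccc4)cc(OCc4ccccc4)c3[C@@H](O)[C@@H]2Br)cc1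
F5 | step 4 | 2-{(1R)-1-[4-(benzyloxy)phenyl]-2-(phenylsulfanyl)ethoxy}-4,6-difluorobenzaldehyde | O=Cc1c(F)cc(F)cc1O[C@@H](CSc1ccccc1)c1ccc(OCc2ccccc2)cc1
F6 | step 7 | (2R,3R,4S)-5,7-bis(benzyloxy)-2-[4-(benzyloxy)phenyl]-4-(2-ethoxyethoxy)chroman-3-ol | c1ccc(COc2ccc(cc2)[C@H]2Oc3cc(OCc4ccccc4)cc(OCc4ccccc4)c3[C@H](OCCOCC)[C@H]2O)cc1
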